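**Retrosynthetic overview**

1. The target has ring A (cyclopentane C4–C5–C7–C8–C9), ring B (cycloheptane C9–C10–C11–C1–C2–C3–C4), ring C (dihydropyran on C1–C2) and ring D (acyl triketone enol). The enabling feature is that the isopropenyl carbon C6 on C5 is a former gem-dimethyl ring carbon, and the hydroxy/angular-methyl pair C8/C9 lies across from C4–C5, so rings A and B are one folded eleven-membered humulene ring.
2. Key disconnection: the ring A bond C5–C7 (retro Wagner–Meerwein ring contraction) together with the ring B bond C4–C9 (retro transannular cation–olefin closure) leads back to the trans-epoxide of a macrocyclic E,E-diene.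
3. The epoxide comes from substrate-controlled epoxidation of C8=C9 in the humulene cycloadduct.
4. Ring C comes from a catalyst-controlled oxa-Diels–Alder reaction of a methylene triketone with C1=C2 of α-humulene. The E-alkene gives the trans B/C fusion, which a cycloheptene could not give, and this step alone fixes the absolute configuration; C8/C9 and then C4/C5 are relayed from it.
5. Ring order: D (phloroglucinol, acylated and dearomatised), then C, then B and A in one event.

Key step: step 5

Remark: carbocycle atoms keep α-humulene numbering (C1–C11) in every compound; β-triketones are drawn as one enol tautomer; the sense of induction of the chiral acid in step 3 cannot be predicted, so the antipode that leads to the 1S,2R series has to be fixed by a first experiment.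

**Step 1**
Reactants: 1 phloroglucinol; 2 2-methylpropanoyl chloride
Product: 3 2-methyl-1-(2,4,6-trihydroxyphenyl)propan-1-one
Conditions: AlCl3 (4 equiv), PhNO2, rt → 65 °C; aq. HCl work-up
Reagents that add atoms: none
Why: Friedel–Crafts C-acylation of the electron-rich triol should stop after one acyl group because the chelated aryl ketone deactivates the ring; no stereocentre is formed.

**Step 2**
Reactants: 3 2-methyl-1-(2,4,6-trihydroxyphenyl)propan-1-one
Product: 4 3,5-dihydroxy-4,6,6-trimethyl-2-(2-methylpropanoyl)cyclohexa-2,4-dien-1-one (norflavesone)
Conditions: NaOMe (3.3 equiv), MeI (3.1 equiv), MeOH, 0 °C → rt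
Reagents that add atoms: methyl iodide, CI
Why: Dearomative C-methylation of the phloroglucinolate places two methyl groups on one free ring carbon and one on the other, the stoichiometry limiting the reaction to three alkylations; the C(CH3)H position enolises, so no stereocentre persists.

**Step 3**
Reactants: 4 norflavesone; 5 α-humulene
Product: 7 (1S,2R)-humulene cycloadduct (trans-fused dihydropyran), via methylene triketone heterodiene 6 (not isolated)
Conditions: Ag2O (1.5 equiv), TEMPO (10 mol %), 4 Å MS, CH2Cl2, −20 °C, cold filtration; then 5 (2 equiv), chiral IDPi acid [imidodiphosphorimidate from 3,3'-bis(3,5-bis(trifluoromethyl)phenyl)-BINOL, N-triflyl] (5 mol %, enantiomer chosen for the 1S,2R series), CH2Cl2, −78 → −60 °C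
Reagents that add atoms: none
Why: Proposed new method: 4 is dehydrogenated at its ring methyl group by Ag2O (nitroxyl-relayed, the classical silver oxide route to ortho-quinone methides) to the electron-poor 1-oxadiene 6, which has no free nucleophilic ring position left for Michael dimerisation; once the basic silver salts are filtered off, the confined chiral acid hydrogen-bonds to the ring carbonyl next to the methylene group and lowers the LUMO, so that at −78 °C only the catalyst-bound heterodiene should react in an asynchronous inverse-demand oxa-Diels–Alder reaction with C1=C2 of 5 (the most nucleophilic trisubstituted alkene): CH2 bonds to C1 and the carbonyl oxygen to the tertiary C2, suprafacially on the E-alkene, which gives the trans ring fusion; the two faces of C1=C2 are enantiotopic and belong to rapidly interconverting planar-chiral conformers of 5, so the chiral pocket sets C1 (S) and C2 (R) by selecting one of them; the closest known reaction types are the uncatalysed, racemic cycloaddition of such methylene triketones with terpene alkenes and the chiral imidodiphosphate-type Brønsted acid-catalysed oxa-Diels–Alder reaction of ortho-quinone methides with unactivated alkenes, so far intramolecular.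

**Step 4**
Reactants: 7 (1S,2R)-humulene cycloadduct
Product: 8 (1S,2R,8R,9R)-8,9-epoxide of 7
Conditions: mCPBA (1.05 equiv), CH2Cl2, −10 °C
Reagents that add atoms: 3-chloroperoxybenzoic acid (mCPBA), O=C(OO)c1cccc(Cl)c1
Why: Prilezhaev epoxidation is stereospecific (E-alkene to trans-epoxide) and should pick the only electron-rich trisubstituted alkene (C4=C5 is disubstituted and neopentylic, the ring D alkenes are push–pull); the peracid should approach the outer face of C8=C9 in the macrocycle conformation fixed by the trans-fused pyran, so C1 and C2 relay to 8R,9R.

**Step 5**
Reactants: 8 (1S,2R,8R,9R)-8,9-epoxide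
Product: 10 target, via tertiary 2-propyl cation 9 (not isolated)
Conditions: p-TsOH·H2O (20 mol %), CH2Cl2, 0 °C → rt
Reagents that add atoms: none
Why: Protonation of the epoxide and ionisation of its tertiary C9–O bond are assisted from the rear by the C4=C5 π bond that lies across the eleven-membered ring, so that C4–C9 forms with inversion at C9 while, concerted but asynchronous, the ring bond C6–C7 shifts to C5 (Wagner–Meerwein 1,2-alkyl shift, which makes the C5–C7 bond), and the 2-propyl cation 9 then loses a methyl proton (E1) to leave the isopropenyl group. The closest known reaction types are the acid-induced transannular cyclisation of humulene and germacrene epoxides and the ring-contracting retropinacol rearrangement of 4,4-dimethyl-3-hydroxy terpenoids. Ring B (C9–C10–C11–C1–C2–C3–C4) closes by transannular 7-exo attack of C4 on C9, which is at the same time the 6-endo closure of a transient cyclohexane C4–C5–C6–C7–C8–C9, and ring A (C4–C5–C7–C8–C9) closes by the 1,2-shift that contracts this cyclohexane. C8 keeps the epoxide configuration, C9 is set by anti opening (hydroxyl trans to the new C4–C9 bond), C4 by the alkene face that the pyran-locked macrocycle (C1, C2) turns toward C9, and C5 by geometry, since C7 and C9 hang on the same face of the E-alkene and both new bonds must form there (H4 and H5 trans, trans-fused hydroazulene). The step needs ring contraction to win over a hydride shift to the C8 ketone, methyl migration and plain proton loss; the substrate should secure this because the π bond is held within bonding distance behind C9–O, because the allylic ring bond C6–C7 stands nearly perpendicular to the alkene plane and is aligned with the p orbital developing at C5 while both methyl groups lie near its nodal plane, and because the shift turns a secondary into a tertiary cation.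

**Compound list**

1 | phloroglucinol (benzene-1,3,5-triol) | Oc1cc(O)cc(O)c1 | starting material
2 | 2-methylpropanoyl chloride (isobutyryl chloride) | CC(C)C(Cl)=O | starting material
3 | 2-methyl-1-(2,4,6-trihydroxyphenyl)propan-1-one | CC(C)C(=O)c1c(O)cc(O)cc1O | intermediate
4 | 3,5-dihydroxy-4,6,6-trimethyl-2-(2-methylpropanoyl)cyclohexa-2,4-dien-1-one (norflavesone, one enol tautomer) | CC(C)C(=O)C1=C(O)C(C)=C(O)C(C)(C)C1=O | intermediate
5 | α-humulene, (1E,4E,8E)-2,6,6,9-tetramethylcycloundeca-1,4,8-triene | C1/C=C(\C)C/C=C/C(C)(C)C/C=C(\C)C1 | starting material
6 | 5-hydroxy-2,2-dimethyl-6-methylidene-4-(2-methylpropanoyl)cyclohex-4-ene-1,3-dione (heterodiene, not isolated) | CC(C)C(=O)C1=C(O)C(=C)C(=O)C(C)(C)C1=O | intermediate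
7 | (1S,2R)-cycloadduct of 6 with C1=C2 of 5: dihydropyran trans-fused to the (4E,8E)-cycloundecadiene, C1–H bonded to the ring D methylene, C2–CH3 bonded to the pyran oxygen | C1[C@@H](CC2=C(O3)C(C)(C)C(=O)C(C(=O)C(C)C)=C2O)[C@@]3(C)C/C=C/C(C)(C)C/C=C(\C)C1 | intermediate
8 | (1S,2R,8R,9R)-8,9-epoxide of 7 (trans-epoxide, 4E alkene kept) | C1[C@@H](CC2=C(O3)C(C)(C)C(=O)C(C(=O)C(C)C)=C2O)[C@@]3(C)C/C=C/C(C)(C)C[C@H]4O[C@]4(C)C1 | intermediate
9 | 2-propyl cation at C6 of the rearranged tetracycle, tosylate ion pair (not isolated) | C[C+](C)[C@@H]1C[C@@H](O)[C@]2(C)CC[C@H]3CC4=C(O[C@]3(C)C[C@@H]12)C(C)(C)C(=O)C(C(=O)C(C)C)=C4O.Cc1ccc(cc1)S(=O)(=O)[O-] | intermediate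
10 | target, (1S,2R,4S,5R,8R,9R) in humulene numbering: C8 hydroxyl cis to the C9 methyl, C4–H trans to the C9 methyl, C5 isopropenyl trans to C3, pyran trans-fused | C=C(C)[C@@H]1C[C@@H](O)[C@]2(C)CC[C@H]3CC4=C(O[C@]3(C)C[C@@H]12)C(C)(C)C(=O)C(C(=O)C(C)C)=C4O | target

**Step count and risks**

Total step count: 5. Longest linear sequence: 5 steps (1 → 3 → 4 → 7 → 8 → 10).

Steps most likely to fail:

1. Step 3 (proposed new method). The risks are insufficient discrimination between the enantiotopic alkene faces because free heterodiene reacts in a racemic background cycloaddition, self-dimerisation of the heterodiene before it meets the alkene, and acid-induced isomerisation of the triene. The fallback sets out from 4 and 5 and uses known chemistry: the one-pot oxidative cycloaddition without chiral acid (TEMPO, Ag2O, CH2Cl2, room temperature) should give the racemate, that is 7 together with its antipode, the (1R,2S)-cycloadduct F1. The enantiomers are then separated by preparative supercritical-fluid chromatography on an amylose tris(3,5-dimethylphenylcarbamate) phase and assigned by electronic circular dichroism or anomalous-dispersion X-ray analysis. The fallback comes back to the route at 7.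

2. Step 5. The risks are diversion of the C9 cation before transannular capture (hydride shift to the C8 ketone, proton loss to allylic alcohols), protic ionisation of the tertiary C2–O bond of the pyran, and re-protonation of the isopropenyl group with migration of the double bond. The fallback sets out from 8 and changes the trigger from a proton to a silyl cation, protecting the enol and the new alcohol in the same operation at the price of one deprotection. With TMSOTf and 2,6-di-tert-butyl-4-methylpyridine in CH2Cl2 at −78 °C, 8 should first give its enol trimethylsilyl ether F2 in the flask, and a second equivalent should open the epoxide as a silyloxonium ion and drive the same cyclisation and ring contraction under proton-free conditions to the bis(trimethylsilyl) ether F3. K2CO3 in MeOH should then remove both silyl groups. The fallback comes back to the route at 10.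

3. Step 2. The risks are over-methylation at the remaining C(CH3)H position, under-methylation and competing O-methylation, which would give mixtures that are hard to separate. The fallback sets out from 2 and reverses the order of C-methylation and acylation. Bought 2-methylbenzene-1,3,5-triol F4 is acylated under the conditions of step 1 to 2-methyl-1-(2,4,6-trihydroxy-3-methylphenyl)propan-1-one F5. Only two C-methylations (NaOMe, MeI, MeOH) are then needed, and either order of attack on the two nucleophilic ring carbons converges on the same product. The fallback comes back to the route at 4.

**Further compounds**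

F1 | step 3 | (1R,2S)-cycloadduct, antipode of 7 | C1[C@H](CC2=C(O3)C(C)(C)C(=O)C(C(=O)C(C)C)=C2O)[C@]3(C)C/C=C/C(C)(C)C/C=C(\C)C1
F2 | step 5 | enol trimethylsilyl ether of epoxide 8 (not isolated) | C1[C@@H](CC2=C(O3)C(C)(C)C(=O)C(C(=O)C(C)C)=C2O[Si](C)(C)C)[C@@]3(C)C/C=C/C(C)(C)C[C@H]4O[C@]4(C)C1
F3 | step 5 | bis(trimethylsilyl) ether of 10 (C8–O and enol O) | C=C(C)[C@@H]1C[C@@H](O[Si](C)(C)C)[C@]2(C)CC[C@H]3CC4=C(O[C@]3(C)C[C@@H]12)C(C)(C)C(=O)C(C(=O)C(C)C)=C4O[Si](C)(C)C
F4 | step 2 | 2-methylbenzene-1,3,5-triol (bought) | Cc1c(O)cc(O)cc1O
F5 | step 2 | 2-methyl-1-(2,4,6-trihydroxy-3-methylphenyl)propan-1-one | CC(C)C(=O)c1c(O)cc(O)c(C)c1O
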